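## Retrosynthetic overview

1. Numbering follows benzofuran. Unprimed atoms belong to the dihydrobenzofuran whose C2 carries the 2,4-dihydroxyphenyl group; primed atoms belong to the one with the styryl group on C6′.
2. Disconnections: ten silyl ethers; the C6′–vinyl and C5–vinyl bonds (two Heck couplings); each dihydrofuran ring back to an (E)-stilbene plus an o-quinone diazide of a bromoresorcinol (C3a–C3/O1–C2 and C3a′–C3′/O1′–C2′).
3. Enabling feature: in the unprimed benzo ring, C3a is ortho to the O1-bearing C7a and para to the C6 hydroxyl. This ring can therefore be written as an o-quinone diazide (C7a=O, C3a=N2). The 2,4-dioxygenated aryl on C2 is the donor that later breaks the C3a–C2 bond.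
4. Key event: the Rh carbene at C3a adds to silylated oxyresveratrol and forms the spiro three-membered ring C3a–C3–C2. That ring takes in C7a and O1 and becomes the five-membered ring while the benzo ring aromatises.
5. Ring order: cyclopropane (C3a, C3, C2), unprimed dihydrofuran, cyclopropane (C3a′, C3′, C2′), primed dihydrofuran. All six benzene rings are bought.

Key step: step 6

Assumption 1: the sense of induction of the chiral Rh(II) catalyst on this new substrate pair cannot be predicted with certainty. The (S)-ligand series is written, and the (R)-series would be used if a test reaction shows the antipode.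

Assumption 2: the spiro carbon of the two transient cyclopropanes is drawn with C=O syn to the donor aryl. This centre disappears in the ring expansion and does not affect the outcome.

Abbreviation: TBS = tert-butyldimethylsilyl; TBSO = its ether oxygen.

## Route

Step 1
Reactants: 1 oxyresveratrol
Product: 2 (E)-2,4,3′,5′-tetrakis(TBSO)stilbene
Conditions: TBSCl (6 equiv), imidazole (10 equiv), DMF, 23 °C
Reagents that add atoms: tert-butyldimethylsilyl chloride, CC(C)(C)[Si](C)(C)Cl
Why: Exhaustive phenol silylation gives fluoride-labile ethers that keep the 2,4-dioxygenated ring a strong π-donor, and the E alkene is untouched.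

Step 2
Reactants: 3 4-bromoresorcinol
Product: 4 4-bromo-6-nitrobenzene-1,3-diol
Conditions: 65% HNO3 (1.0 equiv), AcOH, 10 °C
Reagents that add atoms: nitric acid, O[N+](=O)[O-]
Why: Electrophilic aromatic nitration should go to C6, which is ortho to one hydroxyl and para to the other, because C2 is flanked by both hydroxyls and C5 is meta to both.

Step 3
Reactants: 4 4-bromo-6-nitrobenzene-1,3-diol
Product: 5 4-bromo-5-(TBSO)-2-nitrophenol
Conditions: TBSCl (1.05 equiv), Et3N (1.2 equiv), CH2Cl2, 0 °C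
Reagents that add atoms: tert-butyldimethylsilyl chloride, CC(C)(C)[Si](C)(C)Cl
Why: Chemoselective O-silylation, because the hydroxyl ortho to the nitro group is held in an intramolecular hydrogen bond, so the free and more acidic hydroxyl next to Br (the later C6–O) reacts first, as in the selective 4-O-derivatisation of 2,4-dihydroxyaryl ketones.

Step 4
Reactants: 5 4-bromo-5-(TBSO)-2-nitrophenol
Product: 6 2-amino-4-bromo-5-(TBSO)phenol
Conditions: H2 (1 atm), 5% Pt/C (sulfided), EtOAc, 23 °C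
Reagents that add atoms: none
Why: Catalytic nitro hydrogenation over sulfided platinum, a catalyst type that spares aryl bromides and aryl silyl ethers.

Step 5
Reactants: 6 2-amino-4-bromo-5-(TBSO)phenol
Product: 7 4-bromo-6-diazo-3-(TBSO)cyclohexa-2,4-dien-1-one
Conditions: isoamyl nitrite (1.3 equiv), AcOH (cat.), THF, 0 °C, dark; used at once
Reagents that add atoms: isoamyl nitrite, CC(C)CCON=O
Why: Diazotisation of an o-aminophenol with an alkyl nitrite under nearly neutral conditions, where the diazonium phenol loses its proton to give the neutral, organic-soluble o-quinone diazide.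

Step 6
Reactants: 2 (E)-2,4,3′,5′-tetrakis(TBSO)stilbene; 7 4-bromo-6-diazo-3-(TBSO)cyclohexa-2,4-dien-1-one
Product: 9 (2R,3R)-5-bromo-2-[2,4-bis(TBSO)phenyl]-3-[3,5-bis(TBSO)phenyl]-6-(TBSO)-2,3-dihydrobenzofuran, via spirocyclopropyl dienone 8 (not isolated)
Conditions: Rh2(S-TCPTTL)4 (2 mol %), 2 (1.5 equiv), 4 Å MS, PhCF3, 30 °C, 7 added by syringe pump over 6 h, dark
Reagents that add atoms: none
Why: Proposed new method: Rh(II) takes N2 from 7, and the resulting 2-oxocyclohexadienylidene carbenoid, whose empty orbital at C3a stands perpendicular to the ring, is attacked by the alkene carbon of 2 that lies β to the 2,4-bis(silyloxy)phenyl donor, so that a strongly asynchronous [2+1] transfer closes the three-membered ring C3a–C3–C2 of spirodienone 8. In 8 the C3a–C2 bond is a push–pull bond (donor aryl on C2, a dienone on C3a that becomes a phenolate), so it should heterolyse at the reaction temperature and the oxygen on C7a should add to the quinone-methide-like C2 cation in a 5-exo-trig closure, which is a Cloke–Wilson cyclopropyl ketone to dihydrofuran ring expansion by two atoms (C7a and O1) driven by aromatisation of the benzo ring. The closest known reaction types are the Rh(II)-catalysed formal [3+2] annulation of diazonaphthoquinones and cyclic 2-diazo-1,3-diones with enol ethers and styrenes, the cyclopropanation of olefins with p-quinone diazides to spiro[2.5]octadienones, and the Cloke–Wilson opening of 2-aryl spirocyclopropyl 1,3-diones; new here are the monocyclic resorcinol-derived diazide, the 1,2-diaryl alkene and the asymmetric version. C3 is set in the C3a–C3 bond formation by the chiral pocket of the catalyst and no bond to it is broken afterwards, whereas C2 is set in the ring expansion by C3, since the oxygen adds anti to the C3 aryl to give the trans ring, which is also the thermodynamic isomer because C2–O1 ionisation is reversible. The step needs regioselectivity (C3a bonding to the carbon that bears the 3,5-aryl), which the polarisation of the stilbene secures, and chemoselectivity for the alkene over the silyloxyarenes and over carbene dimerisation, which is secured because every activated arene position is ortho to a bulky TBSO group, 7 is added slowly and 2 is in excess.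

Step 7
Reactants: 10 3,5-dihydroxybenzaldehyde
Product: 11 3,5-bis(TBSO)benzaldehyde
Conditions: TBSCl (2.5 equiv), imidazole (5 equiv), DMF, 23 °C
Reagents that add atoms: tert-butyldimethylsilyl chloride, CC(C)(C)[Si](C)(C)Cl
Why: Standard phenol silylation that leaves the aldehyde unchanged.

Step 8
Reactants: 11 3,5-bis(TBSO)benzaldehyde
Product: 12 3,5-bis(TBSO)styrene
Conditions: MePPh3Br (1.3 equiv), KOt-Bu (1.25 equiv), THF, 0 °C
Reagents that add atoms: methyltriphenylphosphonium bromide, C[P+](c1ccccc1)(c1ccccc1)c1ccccc1.[Br-]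
Why: Wittig methylenation with a non-stabilised ylide, conditions that aryl TBS ethers tolerate.

Step 9
Reactants: 9 (2R,3R)-5-bromo dihydrobenzofuran; 12 3,5-bis(TBSO)styrene
Product: 13 (2R,3R)-5-[(E)-3,5-bis(TBSO)styryl]-2-[2,4-bis(TBSO)phenyl]-3-[3,5-bis(TBSO)phenyl]-6-(TBSO)-2,3-dihydrobenzofuran
Conditions: Pd2(dba)3 (2.5 mol %), P(t-Bu)3·HBF4 (10 mol %), Cy2NMe (2 equiv), 1,4-dioxane, 80 °C
Reagents that add atoms: none
Why: Mizoroki–Heck coupling with a bulky, electron-rich phosphine that activates ortho-oxygenated electron-rich aryl bromides, where syn insertion and syn β-hydride elimination give the E stilbene and the anhydrous amine base leaves C2, C3 and the silyl ethers alone.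

Step 10
Reactants: 14 2,6-dimethoxyaniline
Product: 15 4-bromo-2,6-dimethoxyaniline
Conditions: NBS (1.0 equiv), MeCN, 0 °C
Reagents that add atoms: N-bromosuccinimide, O=C1CCC(=O)N1Br
Why: Electrophilic aromatic bromination para to the amino group, which is the strongest director on the ring.

Step 11
Reactants: 15 4-bromo-2,6-dimethoxyaniline
Product: 16 2-amino-5-bromobenzene-1,3-diol
Conditions: BBr3 (4 equiv), CH2Cl2, −78 to 23 °C; H2O quench, pH 6–7, argon; used at once
Reagents that add atoms: none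
Why: Lewis-acid cleavage of two aryl methyl ethers on a small, robust arene that has no acid-sensitive group yet.

Step 12
Reactants: 16 2-amino-5-bromobenzene-1,3-diol
Product: 17 5-bromo-2-diazo-3-hydroxycyclohexa-3,5-dien-1-one
Conditions: isoamyl nitrite (1.2 equiv), AcOH (cat.), EtOH, 0 °C, dark
Reagents that add atoms: isoamyl nitrite, CC(C)CCON=O
Why: Diazotisation of a symmetric 2-aminoresorcinol, in which loss of one phenolic proton gives a single o-quinone diazide, so no desymmetrisation problem arises.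

Step 13
Reactants: 17 5-bromo-2-diazo-3-hydroxycyclohexa-3,5-dien-1-one
Product: 18 5-bromo-2-diazo-3-(TBSO)cyclohexa-3,5-dien-1-one
Conditions: TBSCl (1.2 equiv), imidazole (2 equiv), CH2Cl2, 0 °C, dark; used at once
Reagents that add atoms: tert-butyldimethylsilyl chloride, CC(C)(C)[Si](C)(C)Cl
Why: O-silylation removes the only acidic O–H that could intercept the carbene by O–H insertion, and both oxygens are equivalent, so one product results.

Step 14
Reactants: 13 (2R,3R)-5-styryl dihydrobenzofuran; 18 5-bromo-2-diazo-3-(TBSO)cyclohexa-3,5-dien-1-one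
Product: 20 (2′R,3′R)-6′-bromo-4′-(TBSO)-3′-[3,5-bis(TBSO)phenyl]-2′-{(2R,3R)-2-[2,4-bis(TBSO)phenyl]-3-[3,5-bis(TBSO)phenyl]-6-(TBSO)-2,3-dihydrobenzofuran-5-yl}-2′,3′-dihydrobenzofuran, via spirocyclopropyl dienone 19 (not isolated)
Conditions: Rh2(S-TCPTTL)4 (3 mol %), 4 Å MS, PhCF3, 40 °C, 18 (2.5 equiv) added by syringe pump over 10 h, dark
Reagents that add atoms: none
Why: Proposed new method: the carbene transfer and ring expansion of step 6 are asked of the 2,6-dioxygenated diazide 18, whose Rh carbenoid at C3a′ is attacked from above the ring plane (so the in-plane ortho TBSO group costs little) by the alkene carbon β to the electron-rich ring carrying O1 and the C6 silyl ether, after which spirodienone 19 opens at its push–pull C3a′–C2′ bond and closes 5-exo-trig through the C7a′ oxygen to the trans ring; C3′ is set by the catalyst, which should override the remote centres of 13, C2′ follows from C3′, and the closest known reaction types are the Rh(II) formal [3+2] annulations of cyclic 2-diazo-1,3-diones and diazonaphthoquinones with styrenes and enol ethers.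

Step 15
Reactants: 21 2,4-dihydroxybenzaldehyde
Product: 22 2,4-bis(TBSO)benzaldehyde
Conditions: TBSCl (2.5 equiv), imidazole (5 equiv), DMF, 23 °C
Reagents that add atoms: tert-butyldimethylsilyl chloride, CC(C)(C)[Si](C)(C)Cl
Why: Standard phenol silylation, with excess reagent also covering the hydrogen-bonded 2-hydroxyl.

Step 16
Reactants: 22 2,4-bis(TBSO)benzaldehyde
Product: 23 2,4-bis(TBSO)styrene
Conditions: MePPh3Br (1.3 equiv), KOt-Bu (1.25 equiv), THF, 0 °C
Reagents that add atoms: methyltriphenylphosphonium bromide, C[P+](c1ccccc1)(c1ccccc1)c1ccccc1.[Br-]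
Why: Wittig methylenation, as in step 8.

Step 17
Reactants: 20 bis(dihydrobenzofuran) bromide; 23 2,4-bis(TBSO)styrene
Product: 24 deca-O-TBS derivative of the target
Conditions: Pd2(dba)3 (2.5 mol %), P(t-Bu)3·HBF4 (10 mol %), Cy2NMe (2 equiv), 1,4-dioxane, 80 °C
Reagents that add atoms: none
Why: Mizoroki–Heck coupling at the unhindered C6′ bromide, which is flanked by two C–H positions, should give the E stilbene by β-arylation of the styrene without touching the four stereocentres.

Step 18
Reactants: 24 deca-O-TBS derivative of the target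
Product: 25 target
Conditions: Et3N·3HF (excess), THF/MeCN, 0 to 23 °C, argon, dark; reversed-phase purification
Reagents that add atoms: none
Why: Fluoride-mediated cleavage of aryl silyl ethers in a weakly acidic buffer avoids the Lewis and Brønsted acids that cyclise stilbenoid dihydrobenzofurans, and any reversible C2–O1 or C2′–O1′ opening recloses to the trans rings dictated by C3 and C3′.

## Compound list

1 | oxyresveratrol | Oc1cc(O)cc(/C=C/c2ccc(O)cc2O)c1 | starting material
2 | (E)-2,4,3′,5′-tetrakis(TBSO)stilbene | CC(C)(C)[Si](C)(C)Oc1cc(O[Si](C)(C)C(C)(C)C)cc(/C=C/c2ccc(O[Si](C)(C)C(C)(C)C)cc2O[Si](C)(C)C(C)(C)C)c1 | intermediate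
3 | 4-bromoresorcinol | Oc1ccc(Br)c(O)c1 | starting material
4 | 4-bromo-6-nitrobenzene-1,3-diol | Oc1cc(O)c([N+](=O)[O-])cc1Br | intermediate
5 | 4-bromo-5-(TBSO)-2-nitrophenol | CC(C)(C)[Si](C)(C)Oc1cc(O)c([N+](=O)[O-])cc1Br | intermediate
6 | 2-amino-4-bromo-5-(TBSO)phenol | CC(C)(C)[Si](C)(C)Oc1cc(O)c(N)cc1Br | intermediate
7 | 4-bromo-6-diazo-3-(TBSO)cyclohexa-2,4-dien-1-one | CC(C)(C)[Si](C)(C)OC1=CC(=O)C(=[N+]=[N-])C=C1Br | intermediate
8 | trans-1-[2,4-bis(TBSO)phenyl]-2-[3,5-bis(TBSO)phenyl]-7-bromo-6-(TBSO)spiro[2.5]octa-5,7-dien-4-one (aryl-bearing carbons configured as in 9) | CC(C)(C)[Si](C)(C)Oc1cc(O[Si](C)(C)C(C)(C)C)cc([C@@H]2[C@]3(C=C(Br)C(O[Si](C)(C)C(C)(C)C)=CC3=O)[C@H]2c2ccc(O[Si](C)(C)C(C)(C)C)cc2O[Si](C)(C)C(C)(C)C)c1 | intermediate (not isolated)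
9 | (2R,3R)-5-bromo-2-[2,4-bis(TBSO)phenyl]-3-[3,5-bis(TBSO)phenyl]-6-(TBSO)-2,3-dihydrobenzofuran | CC(C)(C)[Si](C)(C)Oc1cc(O[Si](C)(C)C(C)(C)C)cc([C@@H]2c3cc(Br)c(O[Si](C)(C)C(C)(C)C)cc3O[C@H]2c2ccc(O[Si](C)(C)C(C)(C)C)cc2O[Si](C)(C)C(C)(C)C)c1 | intermediate
10 | 3,5-dihydroxybenzaldehyde | O=Cc1cc(O)cc(O)c1 | starting material
11 | 3,5-bis(TBSO)benzaldehyde | O=Cc1cc(O[Si](C)(C)C(C)(C)C)cc(O[Si](C)(C)C(C)(C)C)c1 | intermediate
12 | 3,5-bis(TBSO)styrene | C=Cc1cc(O[Si](C)(C)C(C)(C)C)cc(O[Si](C)(C)C(C)(C)C)c1 | intermediate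
13 | (2R,3R)-5-[(E)-3,5-bis(TBSO)styryl]-2-[2,4-bis(TBSO)phenyl]-3-[3,5-bis(TBSO)phenyl]-6-(TBSO)-2,3-dihydrobenzofuran | CC(C)(C)[Si](C)(C)Oc1cc(O[Si](C)(C)C(C)(C)C)cc([C@@H]2c3cc(/C=C/c4cc(O[Si](C)(C)C(C)(C)C)cc(O[Si](C)(C)C(C)(C)C)c4)c(O[Si](C)(C)C(C)(C)C)cc3O[C@H]2c2ccc(O[Si](C)(C)C(C)(C)C)cc2O[Si](C)(C)C(C)(C)C)c1 | intermediate
14 | 2,6-dimethoxyaniline | COc1cccc(OC)c1N | starting material
15 | 4-bromo-2,6-dimethoxyaniline | COc1cc(Br)cc(OC)c1N | intermediate
16 | 2-amino-5-bromobenzene-1,3-diol | Nc1c(O)cc(Br)cc1O | intermediate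
17 | 5-bromo-2-diazo-3-hydroxycyclohexa-3,5-dien-1-one | O=C1C=C(Br)C=C(O)C1=[N+]=[N-] | intermediate
18 | 5-bromo-2-diazo-3-(TBSO)cyclohexa-3,5-dien-1-one | CC(C)(C)[Si](C)(C)OC1=CC(Br)=CC(=O)C1=[N+]=[N-] | intermediate
19 | trans-1,2-diaryl-6-bromo-8-(TBSO)spiro[2.5]octa-5,7-dien-4-one carrying the dihydrobenzofuran-5-yl unit of 13 on C1 and 3,5-bis(TBSO)phenyl on C2 (configured as in 20) | CC(C)(C)[Si](C)(C)Oc1cc(O[Si](C)(C)C(C)(C)C)cc([C@@H]2c3cc([C@@H]4[C@]5(C(=O)C=C(Br)C=C5O[Si](C)(C)C(C)(C)C)[C@H]4c4cc(O[Si](C)(C)C(C)(C)C)cc(O[Si](C)(C)C(C)(C)C)c4)c(O[Si](C)(C)C(C)(C)C)cc3O[C@H]2c2ccc(O[Si](C)(C)C(C)(C)C)cc2O[Si](C)(C)C(C)(C)C)c1 | intermediate (not isolated)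
20 | (2R,3R,2′R,3′R)-bis(dihydrobenzofuran) 6′-bromide, octa-TBS ether (full name in step 14) | CC(C)(C)[Si](C)(C)Oc1cc(O[Si](C)(C)C(C)(C)C)cc([C@@H]2c3cc([C@@H]4Oc5cc(Br)cc(O[Si](C)(C)C(C)(C)C)c5[C@H]4c4cc(O[Si](C)(C)C(C)(C)C)cc(O[Si](C)(C)C(C)(C)C)c4)c(O[Si](C)(C)C(C)(C)C)cc3O[C@H]2c2ccc(O[Si](C)(C)C(C)(C)C)cc2O[Si](C)(C)C(C)(C)C)c1 | intermediate
21 | 2,4-dihydroxybenzaldehyde | O=Cc1ccc(O)cc1O | starting material
22 | 2,4-bis(TBSO)benzaldehyde | O=Cc1ccc(O[Si](C)(C)C(C)(C)C)cc1O[Si](C)(C)C(C)(C)C | intermediate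
23 | 2,4-bis(TBSO)styrene | C=Cc1ccc(O[Si](C)(C)C(C)(C)C)cc1O[Si](C)(C)C(C)(C)C | intermediate
24 | deca-O-TBS derivative of the target (2R,3R,2′R,3′R; E) | CC(C)(C)[Si](C)(C)Oc1cc(O[Si](C)(C)C(C)(C)C)cc([C@@H]2c3cc([C@@H]4Oc5cc(/C=C/c6ccc(O[Si](C)(C)C(C)(C)C)cc6O[Si](C)(C)C(C)(C)C)cc(O[Si](C)(C)C(C)(C)C)c5[C@H]4c4cc(O[Si](C)(C)C(C)(C)C)cc(O[Si](C)(C)C(C)(C)C)c4)c(O[Si](C)(C)C(C)(C)C)cc3O[C@H]2c2ccc(O[Si](C)(C)C(C)(C)C)cc2O[Si](C)(C)C(C)(C)C)c1 | intermediate
25 | target (2R,3R,2′R,3′R; E) | Oc1cc(O)cc([C@@H]2c3cc([C@@H]4Oc5cc(/C=C/c6ccc(O)cc6O)cc(O)c5[C@H]4c4cc(O)cc(O)c4)c(O)cc3O[C@H]2c2ccc(O)cc2O)c1 | target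

## Step count

Total steps: 18.
Longest linear sequence: 9 steps (2, 3, 4, 5, 6, 9, 14, 17, 18).

## Steps most likely to fail

**Step 6.** Carbene transfer to the hindered 1,2-diaryl alkene may lose against attack on the silyloxyarene rings or against azine and dimer formation. The catalyst may also discriminate the alkene faces poorly.

**Step 14.** Congestion at a carbene carbon flanked by C=O and TBSO may slow the bimolecular step. Insertion into silyl C–H bonds or arene attack could then take over, and catalyst control may be eroded by the existing stereocentres.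

The fallback sets out from 13, comes back at 24, and uses the smaller, more electrophilic and well-known diacyl carbene.
- Commercial cyclohexane-1,3-dione is converted by diazo transfer (4-acetamidobenzenesulfonyl azide, Et3N) to 2-diazocyclohexane-1,3-dione F1.
- F1 is annulated onto 13 with Rh2(OAc)4 in fluorobenzene at 70 °C.
- The two trans adducts are diastereomers because the unprimed unit is already enantiopure, so they are separated by chromatography to give the (2′R,3′R)-tetrahydrobenzofuran-4′-one F2.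
- Dehydrogenation of the enolate (LDA, then N-tert-butylbenzenesulfinimidoyl chloride, −78 °C) and tautomerisation give the 4′-phenol F3, and silylation gives the 4′-TBS ether F4.
- Sterically controlled Ir-catalysed C–H borylation ([Ir(OMe)(cod)]2, dtbpy, B2pin2) takes place at C6′, the only aromatic C–H with two C–H neighbours, and gives the 6′-pinacolboronate F5.
- An oxidative boron Heck coupling of F5 with 23 (Pd(OAc)2, 2,9-dimethylphenanthroline, O2) gives 24.

**Step 18.** Tenfold desilylation may stall at partly silylated stages. The free decaphenol may also autoxidise or open at its benzylic C–O bonds during purification.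

The fallback sets out from 24, comes back at 25, and inserts a stable, chromatographable derivative.
- Desilylation with TBAF/AcOH is followed in the same flask by Ac2O/pyridine to give the target's decaacetate F6, which is purified on silica.
- Transesterification with catalytic K2CO3 in degassed MeOH at 0 °C, neutralised with acidic resin, releases 25.

## Further compounds

F1 | step 14 | 2-diazocyclohexane-1,3-dione | O=C1CCCC(=O)C1=[N+]=[N-]
F2 | step 14 | (2′R,3′R)-3′,5′,6′,7′-tetrahydrobenzofuran-4′(2′H)-one annulated on 13 | CC(C)(C)[Si](C)(C)Oc1cc(O[Si](C)(C)C(C)(C)C)cc([C@@H]2c3cc([C@@H]4OC5=C(C(=O)CCC5)[C@H]4c4cc(O[Si](C)(C)C(C)(C)C)cc(O[Si](C)(C)C(C)(C)C)c4)c(O[Si](C)(C)C(C)(C)C)cc3O[C@H]2c2ccc(O[Si](C)(C)C(C)(C)C)cc2O[Si](C)(C)C(C)(C)C)c1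
F3 | step 14 | (2R,3R,2′R,3′R)-bis(dihydrobenzofuran) 4′-phenol | CC(C)(C)[Si](C)(C)Oc1cc(O[Si](C)(C)C(C)(C)C)cc([C@@H]2c3cc([C@@H]4Oc5cccc(O)c5[C@H]4c4cc(O[Si](C)(C)C(C)(C)C)cc(O[Si](C)(C)C(C)(C)C)c4)c(O[Si](C)(C)C(C)(C)C)cc3O[C@H]2c2ccc(O[Si](C)(C)C(C)(C)C)cc2O[Si](C)(C)C(C)(C)C)c1
F4 | step 14 | 4′-TBS ether of F3 | CC(C)(C)[Si](C)(C)Oc1cc(O[Si](C)(C)C(C)(C)C)cc([C@@H]2c3cc([C@@H]4Oc5cccc(O[Si](C)(C)C(C)(C)C)c5[C@H]4c4cc(O[Si](C)(C)C(C)(C)C)cc(O[Si](C)(C)C(C)(C)C)c4)c(O[Si](C)(C)C(C)(C)C)cc3O[C@H]2c2ccc(O[Si](C)(C)C(C)(C)C)cc2O[Si](C)(C)C(C)(C)C)c1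
F5 | step 14 | 6′-pinacolboronate of F4 | CC(C)(C)[Si](C)(C)Oc1cc(O[Si](C)(C)C(C)(C)C)cc([C@@H]2c3cc([C@@H]4Oc5cc(B6OC(C)(C)C(C)(C)O6)cc(O[Si](C)(C)C(C)(C)C)c5[C@H]4c4cc(O[Si](C)(C)C(C)(C)C)cc(O[Si](C)(C)C(C)(C)C)c4)c(O[Si](C)(C)C(C)(C)C)cc3O[C@H]2c2ccc(O[Si](C)(C)C(C)(C)C)cc2O[Si](C)(C)C(C)(C)C)c1
F6 | step 18 | decaacetate of the target | CC(=O)Oc1cc(OC(C)=O)cc([C@@H]2c3cc([C@@H]4Oc5cc(/C=C/c6ccc(OC(C)=O)cc6OC(C)=O)cc(OC(C)=O)c5[C@H]4c4cc(OC(C)=O)cc(OC(C)=O)c4)c(OC(C)=O)cc3O[C@H]2c2ccc(OC(C)=O)cc2OC(C)=O)c1
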